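Elm had half the reagent of birch, yet its target read 20.1 % against 34.0 %, so I reckoned a split, not a rate.

| setting | birch | ash | cedar | elm | blue | violet | ochre |
|---|---|---|---|---|---|---|---|
| starting material | 0.10 M | 0.10 M | 0.10 M | 0.10 M | 0.10 M (fed, over 1.5 min) | 0.10 M | 0.10 M |
| reagent | 0.15 M | 0.15 M | 0.15 M | 0.075 M | 0.150 M | 0.150 M | 0.150 M (fed, over 1.5 min) |
| second substrate | 0.050 M | 0.025 M | 0.038 M | 0.050 M | 0.0500 M | 0.0500 M | 0.0500 M |
| remark | run made earlier | run made earlier | run made earlier | run made earlier | all else is in the flask from the start; the feed brings no volume worth counting | everything together at the start | all else is in the flask from the start; the feed brings no volume worth counting |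
| time |  |  |  |  | 4.0 min | 4.0 min | 4.0 min |

| run | time / min | target / % | starting material / % |
|---|---|---|---|
| birch | 0.500 | 26.6 | 20.5 |
| birch | 1.00 | 33.0 | 8.8 |
| birch | 1.33 | 33.2 | 5.4 |
| birch | 2.00 | 33.8 | 2.8 |
| birch | 2.50 | 34.0 | 2.4 |
| ash | 1.00 | 35.6 | 7.6 |
| ash | 2.00 | 34.0 | 3.4 |
| ash | 3.00 | 32.5 | 2.3 |
| ash | 4.00 | 33.2 | 2.7 |
| ash | 5.00 | 34.0 | 2.1 |
| cedar | 0.417 | 28.2 | 24.9 |
| cedar | 0.667 | 30.2 | 13.6 |
| cedar | 1.33 | 34.5 | 4.3 |
| cedar | 2.50 | 34.8 | 1.5 |
| cedar | 5.00 | 34.7 | 3.8 |
| elm | 0.417 | 14.1 | 33.3 |
| elm | 1.33 | 18.9 | 5.7 |
| elm | 2.00 | 20.1 | 4.8 |
| elm | 3.00 | 19.3 | 3.8 |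
| elm | 5.00 | 20.1 | 3.4 |

(scatter of a reading: 1 percentage point)

- amounts and yields of target count idle adduct too
- what may be going on: second substrate + reagent <-> second product; starting material + reagent <-> target; starting material <-> dormant form; second substrate + target <-> idle adduct

* the flask that comes out highest in amount of target, in percent of the starting material charged, or "all alike" when all lie within 1.5 percentage points (blue / violet / ochre / all alike)
* target at the end, in percent of the starting material charged, blue
* target at the end, in percent of the starting material charged, violet
* target at the end, in percent of the starting material charged, ochre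

Starting material leaves by two ways, to target and to dormant form. Dividing one rate by the other removes time: target over dormant form should equal reagent over a fixed level. I counted as dormant form whatever the last reading left unaccounted. Birch then gave 0.281 M and elm 0.285 M. I call this reading the even-split reagent: the charged reagent at which target and dormant form come out equal in this reckoning, read with second substrate at 0.050 M. Charged reagent over this level is a selectivity factor.

For violet my share of target was 34.8 %, and blue, fed into the charged reagent, got the same. Birch's first reading gave a total loss of 3.17 /min, of which I gave the dormant way 2.07 /min, a lifetime on that way of 0.484 min. In ochre the feed brings 0.0484 M in that lifetime, so I reckoned its first pass at 14.7 %.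

The forecast chose violet, with 34 % for blue, 34 % for violet and 18 % for ochre, saying of ochre that “Feeding reagent sends most material dormant first”. My ochre figure, for the first pass with no return, stood lower than that number for the end.

The flasks gave 33.4 % in blue, 34.9 % in violet and 18.7 % in ochre, so violet stood highest.

    second substrate + reagent ⇌ second product (K = 14.0 /M, k = 0.360 /M/s)
    starting material + reagent ⇌ target (K = 57.0 /M, k = 0.160 /M/s)
    starting material ⇌ dormant form (K = 19.0, k = 0.0360 /s)
    second substrate + target ⇌ idle adduct, settled at all times (K = 98.0 /M)

Violet, birch's recipe, held target over dormant form at 0.564 at 4.00 min, against 0.535 read from birch at 2.50 min. The neighbouring flask is ochre stopped at 1.5 min, the end of its feed. The same reckoning gave it a split of 0.172 and a share of 14.7 %. That flask held 12.3 % target and 82.8 % dormant form, a split of 0.149. Ochre then gained 6.4 percentage points of target by 4.00 min, while its dormant form fell to 78.2 %.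

Readings and results are calculated with constants of no real substance, and the scatter is random.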